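**Plan**

1. Feature: the γ-lactone bond C2–C3 joins an acetate unit on the C4 oxygen to C3, the O–CH2 carbon of the 1,2-dioxane (ring locants O1–O2–C3–C4–C5–C6); the carbenoid carbon and C3–H are 1,5-related and the C–H is activated by O2.
2. Retrosynthetic cuts, in order: C2–C3 (Rh carbenoid C–H insertion), the C4–O ester, C5'–C6' of the diene (side chain C1'–C8' counted from C6; carboalumination/Negishi coupling), the alkyne carbon, C6–C1' (peroxycarbenium ion + dienol silyl ether), O2–C3 (hydroperoxide opening an epoxide), C5–C6 (Grignard opening of a glycidol).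
3. Forward: the 1,2-dioxane is closed first, the side chain is grown outwards from C6, and the lactone ring is closed last on the preformed dioxane.
4. Stereochemistry: C4 from (R)-2-methylglycidol; C6 by axial attack on the cyclic peroxycarbenium ion anti to the C4 methyl; C2' by iminium-catalysed transfer hydrogenation; both alkenes E by syn-carbometalation and syn-hydrozirconation; C3 by the cis ring fusion that 1,5-insertion enforces.

Key step: step 15

Assumption: the facial sense of the imidazolidinone-catalysed transfer hydrogenation known for β-aryl-β-methyl enals is taken to hold when the large β-substituent is the dioxanylmethyl group; on that basis the (S)-catalyst gives the required C2' configuration.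

**Route**

Step 1
Reactants: 1 (R)-2-methylglycidol; 2 isopropenylmagnesium bromide
Product: 3 (S)-2,4-dimethylpent-4-ene-1,2-diol
Conditions: 2 (2.5 equiv), CuI (10 mol%), THF, −30 → 0 °C
Reagents that add atoms: none
Why: Copper-catalysed Grignard opening of the epoxide at its CH2 carbon (SN2) leaves the quaternary centre untouched; it becomes C4, and the descriptor changes from R to S only because the ligand priorities change.

Step 2
Reactants: 3 (S)-2,4-dimethylpent-4-ene-1,2-diol
Product: 4 (S)-2-hydroxy-2,4-dimethylpent-4-en-1-yl 4-methylbenzenesulfonate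
Conditions: TsCl, Et3N, Bu2SnO (cat.), CH2Cl2, 0 °C → rt
Reagents that add atoms: p-toluenesulfonyl chloride, Cc1ccc(cc1)S(Cl)(=O)=O
Why: Tin-catalysed selective sulfonylation of the primary hydroxyl of a 1,2-diol; the tertiary alcohol should not react.

Step 3
Reactants: 4 (S)-2-hydroxy-2,4-dimethylpent-4-en-1-yl 4-methylbenzenesulfonate
Product: 5 (2S)-4-hydroperoxy-2-hydroxy-4-methoxy-2-methylpentyl 4-methylbenzenesulfonate (both C4 epimers)
Conditions: O3, CH2Cl2/MeOH (4:1), −78 °C; N2 purge, no reductant
Reagents that add atoms: ozone, [O-][O+]=O; methanol, CO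
Why: Ozonolysis with methanol capture of the carbonyl oxide (Criegee mechanism); the disubstituted carbon should carry the carbonyl oxide and the CH2 terminus leaves as formaldehyde, giving the α-methoxy hydroperoxide.

Step 4
Reactants: 5 (2S)-4-hydroperoxy-2-hydroxy-4-methoxy-2-methylpentyl 4-methylbenzenesulfonate
Product: 8 triethyl{[(4S)-6-methoxy-4,6-dimethyl-1,2-dioxan-4-yl]oxy}silane (both C6 epimers), via hydroperoxy epoxide 6 (not isolated), via dioxanol potassium salt 7 (not isolated)
Conditions: KOt-Bu (2.1 equiv), 18-crown-6 (cat.), THF, −20 → 0 °C; then Et3SiCl, 0 °C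
Reagents that add atoms: chlorotriethylsilane, CC[Si](Cl)(CC)CC
Why: The base closes the epoxide (intramolecular Williamson reaction) and the hydroperoxide anion opens it at the CH2 carbon (6-endo SN2, the only epoxide carbon open to substitution under basic conditions), so the C4–O bond and configuration are untouched; the tertiary alkoxide released is silylated in the same flask.

Step 5
Reactants: 9 3-methylbut-2-enal
Product: 10 (E)-tert-butyldimethyl[(3-methylbuta-1,3-dien-1-yl)oxy]silane
Conditions: TBSOTf, Et3N, Et2O, 0 °C → rt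
Reagents that add atoms: tert-butyldimethylsilyl trifluoromethanesulfonate, CC(C)(C)[Si](C)(C)OS(=O)(=O)C(F)(F)F
Why: Soft enolisation (O-silylation, then γ-deprotonation by the amine) is the standard way to the dienol silyl ether of a β-methyl enal.

Step 6
Reactants: 8 triethyl{[(4S)-6-methoxy-4,6-dimethyl-1,2-dioxan-4-yl]oxy}silane; 10 (E)-tert-butyldimethyl[(3-methylbuta-1,3-dien-1-yl)oxy]silane
Product: 11 4-[(4S,6R)-4,6-dimethyl-4-(triethylsilyloxy)-1,2-dioxan-6-yl]-3-methylbut-2-enal (E/Z mixture)
Conditions: 10 (1.5 equiv), TMSOTf (0.3 equiv), CH2Cl2, −78 °C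
Reagents that add atoms: none
Why: The Lewis acid ionises either C6 epimer to the same cyclic peroxycarbenium ion, which the dienol ether attacks through its terminal carbon (vinylogous Mukaiyama-type addition, as known for silyl enol ethers with 3-alkoxy-1,2-dioxanes); axial attack on the half-chair with the C4 methyl pseudo-equatorial and the silyloxy group pseudo-axial brings the new carbon in anti to the C4 methyl and should set C6 as R.

Step 7
Reactants: 11 4-[(4S,6R)-4,6-dimethyl-4-(triethylsilyloxy)-1,2-dioxan-6-yl]-3-methylbut-2-enal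
Product: 12 (3S)-4-[(4S,6R)-4,6-dimethyl-4-(triethylsilyloxy)-1,2-dioxan-6-yl]-3-methylbutanal
Conditions: (S)-2-tert-butyl-3-methylimidazolidin-4-one·Cl3CCO2H (20 mol%), Hantzsch ester (1.2 equiv), CHCl3, −30 °C
Reagents that add atoms: none
Why: Iminium-catalysed transfer hydrogenation (organocatalytic conjugate reduction) delivers hydride to the unshielded face of the β-carbon, and both alkene isomers converge; this sets C2', which is S in 12 and R from 13 onwards only through a change of ligand priorities.

Step 8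
Reactants: 12 (3S)-4-[(4S,6R)-4,6-dimethyl-4-(triethylsilyloxy)-1,2-dioxan-6-yl]-3-methylbutanal
Product: 13 triethyl{[(4S,6R)-4,6-dimethyl-6-[(2R)-2-methylpent-4-yn-1-yl]-1,2-dioxan-4-yl]oxy}silane
Conditions: dimethyl (1-diazo-2-oxopropyl)phosphonate, K2CO3, MeOH, 0 °C → rt
Reagents that add atoms: dimethyl (1-diazo-2-oxopropyl)phosphonate, COP(=O)(OC)C(=[N+]=[N-])C(C)=O
Why: Seyferth–Gilbert homologation with the Ohira–Bestmann reagent turns the aldehyde into the terminal alkyne under carbonate conditions that should leave the peroxide, the silyl ether and the β-stereocentre alone.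

Step 9
Reactants: 14 3-phenyl-1-propyne
Product: 15 1-phenyl-2-butyne
Conditions: n-BuLi (1.0 equiv), THF, −78 °C; MeI, −78 °C → rt
Reagents that add atoms: iodomethane, CI
Why: Deprotonation of the terminal alkyne and SN2 methylation of the lithium acetylide.

Step 10
Reactants: 15 1-phenyl-2-butyne
Product: 17 (E)-(3-iodobut-2-en-1-yl)benzene, via alkenylzirconocene chloride 16 (not isolated)
Conditions: Cp2Zr(H)Cl (1.5 equiv), THF, rt → 40 °C; then I2, 0 °C
Reagents that add atoms: iodine, II
Why: Hydrozirconation is a syn addition, and equilibration with excess Schwartz reagent should place zirconium on the less hindered, methyl-bearing carbon; iodinolysis with retention gives the E iodide.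

Step 11
Reactants: 13 triethyl{[(4S,6R)-4,6-dimethyl-6-[(2R)-2-methylpent-4-yn-1-yl]-1,2-dioxan-4-yl]oxy}silane; 17 (E)-(3-iodobut-2-en-1-yl)benzene
Product: 19 triethyl{[(4S,6R)-4,6-dimethyl-6-[(2R,4E,6E)-2,4,6-trimethyl-8-phenylocta-4,6-dien-1-yl]-1,2-dioxan-4-yl]oxy}silane, via alkenyl dimethylalane 18 (not isolated)
Conditions: AlMe3 (3 equiv), Cp2ZrCl2 (cat.), H2O (1 equiv), CH2Cl2, −23 °C; then 17, ZnCl2 (0.3 equiv), Pd2(dba)3/P(2-furyl)3 (cat.), THF, rt
Reagents that add atoms: trimethylaluminium, C[Al](C)C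
Why: Zirconium-catalysed syn-carboalumination of the terminal alkyne (methyl to the internal carbon) followed by zinc/palladium-mediated Negishi coupling with retention at both alkenyl partners should give the E,E-diene.

Step 12
Reactants: 19 triethyl{[(4S,6R)-4,6-dimethyl-6-[(2R,4E,6E)-2,4,6-trimethyl-8-phenylocta-4,6-dien-1-yl]-1,2-dioxan-4-yl]oxy}silane
Product: 20 (4S,6R)-4,6-dimethyl-6-[(2R,4E,6E)-2,4,6-trimethyl-8-phenylocta-4,6-dien-1-yl]-1,2-dioxan-4-ol
Conditions: HF·pyridine, pyridine, THF, 0 °C → rt
Reagents that add atoms: none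
Why: Fluoride cleavage of the tertiary triethylsilyl ether; peroxide and diene are inert to buffered HF.

Step 13
Reactants: 20 (4S,6R)-4,6-dimethyl-6-[(2R,4E,6E)-2,4,6-trimethyl-8-phenylocta-4,6-dien-1-yl]-1,2-dioxan-4-ol
Product: 21 (4S,6R)-4,6-dimethyl-6-[(2R,4E,6E)-2,4,6-trimethyl-8-phenylocta-4,6-dien-1-yl]-1,2-dioxan-4-yl bromoacetate
Conditions: BrCH2COBr, pyridine, CH2Cl2, 0 °C
Reagents that add atoms: bromoacetyl bromide, BrCC(Br)=O
Why: Acylation of the hindered tertiary alcohol with a reactive acid bromide.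

Step 14
Reactants: 21 (4S,6R)-4,6-dimethyl-6-[(2R,4E,6E)-2,4,6-trimethyl-8-phenylocta-4,6-dien-1-yl]-1,2-dioxan-4-yl bromoacetate
Product: 22 (4S,6R)-4,6-dimethyl-6-[(2R,4E,6E)-2,4,6-trimethyl-8-phenylocta-4,6-dien-1-yl]-1,2-dioxan-4-yl diazoacetate
Conditions: TsNHNHTs, DBU, THF, 0 °C
Reagents that add atoms: N,N'-ditosylhydrazine, Cc1ccc(cc1)S(=O)(=O)NNS(=O)(=O)c1ccc(C)cc1
Why: Diazoacetate formation from a bromoacetate: N-alkylation of the ditosylhydrazine and twofold sulfinate elimination, a short cold exposure to amidine base that the saturated dioxane should tolerate.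

Step 15
Reactants: 22 (4S,6R)-4,6-dimethyl-6-[(2R,4E,6E)-2,4,6-trimethyl-8-phenylocta-4,6-dien-1-yl]-1,2-dioxan-4-yl diazoacetate
Product: 23 target CNP0272658.1, the (3S,4S,6R)-1,2-dioxane cis-fused at C3–C4 to the γ-lactone
Conditions: Rh2(acam)4 (1 mol%), CH2Cl2, 40 °C, 22 added by syringe pump (final ≤ 5 mM)
Reagents that add atoms: none
Why: Proposed new method: loss of N2 gives a rhodium carbenoid that inserts through a concerted three-centre transition state into the equatorial C3–H bond and forms C2–C3; such an insertion geminal to a peroxide oxygen has not been shown, but O2 should act like an ether oxygen in stabilising the positive charge that builds up on C3. The closest known reaction type is the dirhodium carboxamidate-catalysed 1,5-insertion of 2-alkoxyethyl and 1,3-dioxan-5-yl diazoacetates into O–C–H bonds to give β-alkoxy γ-lactones. The lactone closes as a five-membered ring by 1,5 C–H insertion and is fused cis to the dioxane. The new centre C3 is controlled by C4, because only the C3–H on the face of the ester oxygen can reach the carbenoid and a trans-fused 5/6 system cannot form. The step needs C3–H to win over C5–H, the C4 methyl, the remote diene and the O–O bond: the lone pair on O2 activates C3–H, C5 lies between two quaternary carbons and β to two oxygens, and the methyl C–H is primary. The amidate ligands temper the carbenoid, slow addition at high dilution suppresses bimolecular cyclopropanation, and the dialkyl peroxide has no O–H through which it could oxidise the catalyst.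

**Compound list**

1 | (R)-2-methylglycidol | OC[C@]1(C)CO1 | starting material
2 | isopropenylmagnesium bromide | CC(=C)[Mg]Br | starting material
3 | (S)-2,4-dimethylpent-4-ene-1,2-diol | C=C(C)C[C@](C)(O)CO | intermediate
4 | (S)-2-hydroxy-2,4-dimethylpent-4-en-1-yl 4-methylbenzenesulfonate | C=C(C)C[C@](C)(O)COS(=O)(=O)c1ccc(C)cc1 | intermediate
5 | (2S)-4-hydroperoxy-2-hydroxy-4-methoxy-2-methylpentyl 4-methylbenzenesulfonate (both C4 epimers) | COC(C)(OO)C[C@](C)(O)COS(=O)(=O)c1ccc(C)cc1 | intermediate
6 | (S)-2-(2-hydroperoxy-2-methoxypropyl)-2-methyloxirane (present as its potassium peroxide salt) | COC(C)(OO)C[C@@]1(C)CO1 | intermediate (not isolated)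
7 | (4S)-6-methoxy-4,6-dimethyl-1,2-dioxan-4-ol (present as its potassium alkoxide; both C6 epimers) | COC1(C)C[C@](C)(O)COO1 | intermediate (not isolated)
8 | triethyl{[(4S)-6-methoxy-4,6-dimethyl-1,2-dioxan-4-yl]oxy}silane (both C6 epimers) | COC1(C)C[C@](C)(O[Si](CC)(CC)CC)COO1 | intermediate
9 | 3-methylbut-2-enal | CC(C)=CC=O | starting material
10 | (E)-tert-butyldimethyl[(3-methylbuta-1,3-dien-1-yl)oxy]silane | C=C(C)/C=C/O[Si](C)(C)C(C)(C)C | intermediate
11 | 4-[(4S,6R)-4,6-dimethyl-4-(triethylsilyloxy)-1,2-dioxan-6-yl]-3-methylbut-2-enal (E/Z mixture) | O=CC=C(C)C[C@]1(C)C[C@](C)(O[Si](CC)(CC)CC)COO1 | intermediate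
12 | (3S)-4-[(4S,6R)-4,6-dimethyl-4-(triethylsilyloxy)-1,2-dioxan-6-yl]-3-methylbutanal | O=CC[C@@H](C)C[C@]1(C)C[C@](C)(O[Si](CC)(CC)CC)COO1 | intermediate
13 | triethyl{[(4S,6R)-4,6-dimethyl-6-[(2R)-2-methylpent-4-yn-1-yl]-1,2-dioxan-4-yl]oxy}silane | C#CC[C@@H](C)C[C@]1(C)C[C@](C)(O[Si](CC)(CC)CC)COO1 | intermediate
14 | 3-phenyl-1-propyne | C#CCc1ccccc1 | starting material
15 | 1-phenyl-2-butyne | CC#CCc1ccccc1 | intermediate
16 | (E)-chlorobis(cyclopentadienyl)(4-phenylbut-2-en-2-yl)zirconium | C/C(=C\Cc1ccccc1)[Zr](Cl)(C1C=CC=C1)C1C=CC=C1 | intermediate (not isolated)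
17 | (E)-(3-iodobut-2-en-1-yl)benzene | C/C(I)=C\Cc1ccccc1 | intermediate
18 | dimethyl[(1E,4R)-5-[(4S,6R)-4,6-dimethyl-4-(triethylsilyloxy)-1,2-dioxan-6-yl]-2,4-dimethylpent-1-en-1-yl]alane | C[Al](C)/C=C(\C)C[C@@H](C)C[C@]1(C)C[C@](C)(O[Si](CC)(CC)CC)COO1 | intermediate (not isolated)
19 | triethyl{[(4S,6R)-4,6-dimethyl-6-[(2R,4E,6E)-2,4,6-trimethyl-8-phenylocta-4,6-dien-1-yl]-1,2-dioxan-4-yl]oxy}silane | CC(=C\Cc1ccccc1)/C=C(\C)C[C@@H](C)C[C@]1(C)C[C@](C)(O[Si](CC)(CC)CC)COO1 | intermediate
20 | (4S,6R)-4,6-dimethyl-6-[(2R,4E,6E)-2,4,6-trimethyl-8-phenylocta-4,6-dien-1-yl]-1,2-dioxan-4-ol | CC(=C\Cc1ccccc1)/C=C(\C)C[C@@H](C)C[C@]1(C)C[C@](C)(O)COO1 | intermediate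
21 | (4S,6R)-4,6-dimethyl-6-[(2R,4E,6E)-2,4,6-trimethyl-8-phenylocta-4,6-dien-1-yl]-1,2-dioxan-4-yl bromoacetate | CC(=C\Cc1ccccc1)/C=C(\C)C[C@@H](C)C[C@]1(C)C[C@](C)(OC(=O)CBr)COO1 | intermediate
22 | (4S,6R)-4,6-dimethyl-6-[(2R,4E,6E)-2,4,6-trimethyl-8-phenylocta-4,6-dien-1-yl]-1,2-dioxan-4-yl diazoacetate | CC(=C\Cc1ccccc1)/C=C(\C)C[C@@H](C)C[C@]1(C)C[C@](C)(OC(=O)C=[N+]=[N-])COO1 | intermediate
23 | CNP0272658.1: (3S,4S,6R)-4,6-dimethyl-6-[(2R,4E,6E)-2,4,6-trimethyl-8-phenylocta-4,6-dien-1-yl]-1,2-dioxane cis-fused at C3–C4 to a γ-lactone (C4–O–CO–CH2–C3) | CC(=C\Cc1ccccc1)/C=C(\C)C[C@@H](C)C[C@]1(C)C[C@]2(C)OC(=O)C[C@@H]2OO1 | target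

**Counts**

Total step count: 15. Longest linear sequence: 12 steps (1–4, 6–8, 11–15), from (R)-2-methylglycidol.

**Steps most likely to fail**

Step 15. The carbenoid may be diverted into cyclopropanation of the remote diene, into insertion at C5–H or the C4 methyl, or onto a peroxide oxygen with ensuing O–O cleavage. The fallback uses known chemistry and closes the lactone by conjugate addition of a hydroperoxide to a butenolide, so that O2–C3 is formed in place of C2–C3. It sets out from diol 3 and comes back to the route at 23. Oxidation of the primary alcohol (TEMPO, PhI(OAc)2) should give (S)-2-hydroxy-2,4-dimethylpent-4-enal F1. Ketenylidenetriphenylphosphorane should convert it, by O-acylation and intramolecular Wittig reaction, into (S)-5-methyl-5-(2-methylprop-2-en-1-yl)furan-2(5H)-one F2. Ozonolysis in CH2Cl2–MeOH should give (5S)-5-(2-hydroperoxy-2-methoxypropyl)-5-methylfuran-2(5H)-one F3. Et2NH in CF3CH2OH should close the dioxane by intramolecular oxa-Michael addition to give the cis-fused 6-methoxy peroxylactone F4. F4 then takes the place of 8 in the operations of steps 6, 7 and 8, giving the lactone enal F5, the lactone aldehyde F6 and the lactone alkyne F7. Carboalumination–coupling of F7 with 17 as in step 11 gives 23.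

Step 11. The O–O bond may be cleaved by the organoaluminium/zirconium reagents acting as Lewis acids or alkyl donors, or by Pd(0)/phosphine, during the one-pot carboalumination–coupling. The fallback sets out from alkyne 13 and comes back at 19. Copper-catalysed borylmethylation of the alkyne (CuCl/ligand, B2pin2, MeI, NaOt-Bu, THF) should give the (E)-2-methylalkenyl pinacol boronate F8 without any organoaluminium reagent. Suzuki–Miyaura coupling of F8 with 17 (Pd catalyst, aqueous K3PO4) then gives 19.

Step 7. The iminium ion is in equilibrium with a dienamine, through which the C6 peroxide oxygen (δ to the aldehyde) may be expelled with opening of the dioxane; facial control may also be incomplete. The fallback sets out from 11 (E isomer) and comes back at 12. An ene-reductase of the Old Yellow Enzyme family (NADPH recycled with glucose/glucose dehydrogenase, buffer pH 7, co-solvent) transfers hydride from the flavin to the β-carbon without an amine and hence without a dienamine. No new compound is made (F0).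

**Further compounds**

F1 | step 15 | (S)-2-hydroxy-2,4-dimethylpent-4-enal | C=C(C)C[C@](C)(O)C=O
F2 | step 15 | (S)-5-methyl-5-(2-methylprop-2-en-1-yl)furan-2(5H)-one | C=C(C)C[C@]1(C)OC(=O)C=C1
F3 | step 15 | (5S)-5-(2-hydroperoxy-2-methoxypropyl)-5-methylfuran-2(5H)-one (both ketal epimers) | COC(C)(OO)C[C@]1(C)OC(=O)C=C1
F4 | step 15 | (3S,4S)-6-methoxy-4,6-dimethyl-1,2-dioxane cis-fused at C3–C4 to the γ-lactone (6-methoxy peroxylactone, both C6 epimers) | COC1(C)C[C@]2(C)OC(=O)C[C@@H]2OO1
F5 | step 15 | lactone enal: (3S,4S,6R)-peroxylactone bearing 2-methyl-4-oxobut-2-en-1-yl at C6 (E/Z mixture) | O=CC=C(C)C[C@]1(C)C[C@]2(C)OC(=O)C[C@@H]2OO1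
F6 | step 15 | lactone aldehyde: (3S,4S,6R)-peroxylactone bearing (2S)-2-methyl-4-oxobutyl at C6 | O=CC[C@@H](C)C[C@]1(C)C[C@]2(C)OC(=O)C[C@@H]2OO1
F7 | step 15 | lactone alkyne: (3S,4S,6R)-peroxylactone bearing (2R)-2-methylpent-4-yn-1-yl at C6 | C#CC[C@@H](C)C[C@]1(C)C[C@]2(C)OC(=O)C[C@@H]2OO1
F8 | step 11 | 2-[(1E,4R)-5-[(4S,6R)-4,6-dimethyl-4-(triethylsilyloxy)-1,2-dioxan-6-yl]-2,4-dimethylpent-1-en-1-yl]-4,4,5,5-tetramethyl-1,3,2-dioxaborolane | CC1(C)OB(/C=C(\C)C[C@@H](C)C[C@]2(C)C[C@](C)(O[Si](CC)(CC)CC)COO2)OC1(C)C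
F0 | step 7 | none | none
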